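I started from the late end of the runs. Over the last interval, from 9.5 min to 18 min, each slope can be set against what the overall equation leaves in the flask: the charge less the mean Pdt of that interval.

the same everywhere: Ctl 0.0200 M
- Thursday's: Sbt 1.00 M; Ptn 1.50 M
- Wednesday's: Sbt 0.600 M; Ptn 1.10 M
- Tuesday's: Sbt 1.50 M; Ptn 1.50 M
- Saturday's: Sbt 3.00 M; Ptn 1.50 M; time 18 min

| run | time / min | [Pdt] / M |
|---|---|---|
| Thursday's run | 0.72 | 0.035 |
| Thursday's run | 1.4 | 0.076 |
| Thursday's run | 2.6 | 0.132 |
| Thursday's run | 5.0 | 0.240 |
| Thursday's run | 9.5 | 0.399 |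
| Thursday's run | 18 | 0.595 |
| Wednesday's run | 0.72 | 0.024 |
| Wednesday's run | 1.4 | 0.041 |
| Wednesday's run | 2.6 | 0.078 |
| Wednesday's run | 5.0 | 0.128 |
| Wednesday's run | 9.5 | 0.225 |
| Wednesday's run | 18 | 0.335 |
| Tuesday's run | 0.72 | 0.048 |
| Tuesday's run | 1.4 | 0.126 |
| Tuesday's run | 2.6 | 0.191 |
| Tuesday's run | 5.0 | 0.337 |
| Tuesday's run | 9.5 | 0.564 |
| Tuesday's run | 18 | 0.825 |

(readings scatter by 0.01 M)

- Overall: Sbt + Ptn -> Pdt, with Ctl as catalyst.
- Constant volume, constant temperature.
- A reading of a species includes what of it is bound.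
- An order is taken over about fifteen percent of the charge, up and down.

- order of the initial rate in [Ptn], near the charge of the Thursday's run, the rate being that where two percent of its Sbt are Pdt
- order of the initial rate in [Sbt], near the charge of the Thursday's run, the rate being that where two percent of its Sbt are Pdt (one fixed amount of Pdt, the same in the runs compared)
- the Wednesday's run starts with 0.400 M less of Sbt and of Ptn than the Thursday's run, and with no Pdt. Compared where both hold the same amount of Sbt, once fifteen percent of what the Wednesday's run was charged with has turned into Pdt, is the Wednesday's run faster, slower or alike (within a tenth)?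
- Pdt in the Saturday's run at 18 min, as a share of the Sbt charged

Tuesday's run was the zero of my scale. Charged equally, it keeps [Sbt] and [Ptn] equal as Pdt forms, while Thursday's and Wednesday's runs keep excesses of Ptn of 0.500 M and 0.500 M. The late readings gave:

Thursday's run: slope 0.0231 M min⁻¹, [Sbt] 0.503 M, [Ptn] 1.00 M

Tuesday's run: slope 0.0307 M min⁻¹, [Sbt] 0.806 M, [Ptn] 0.806 M

Wednesday's run: slope 0.0129 M min⁻¹, [Sbt] 0.320 M, [Ptn] 0.820 M

Tuesday's and Wednesday's runs hold nearly the same [Ptn], so their slopes gave a late Sbt order of 0.936. I divided that out of Thursday's slope over Tuesday's, and what remained, on a log scale against their [Ptn] ratio, I called the late Ptn order: 0.704. It is a reading, since each slope carries a scatter of 0.00166 M min⁻¹.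

Thursday's and Wednesday's runs share one excess, so at equal [Sbt] they hold equal [Ptn], and my rate law called them alike.

In Saturday's run Ptn is the limiting reagent. I booked its charge in steps of 6.00 min, scaling Tuesday's slope by both orders and taking each step's rate at its middle. I reckoned a start rate of 0.163 M min⁻¹.

Ptn charged: 1.50 M

Into Pdt by 6.00 min: 0.627 M; rate then 0.0893 M min⁻¹

Into Pdt by 12.0 min: a further 0.370 M; rate then 0.0517 M min⁻¹

Into Pdt by 18 min: a further 0.222 M

Ptn still outside Pdt: 0.281 M

So I reckoned Pdt at 40.6% of the Sbt charged.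

The forecast gave 0.4 for the Ptn order, 0.85 for the Sbt order, alike for the comparison and 39% for Saturday's run, holding that “Wednesday implies a Ptn order of about 0.4”. My late Ptn order, which I took as my answer for the early order asked, stood higher, and my share for Saturday's run a little higher.

The flask gave 0.67 for the Ptn order, 0.89 for the Sbt order, alike for the comparison and 39.2% for Saturday's run.

    Ctl + Ptn ⇌ Ctl.Ptn, settled at all times (0.4620 M⁻¹)
    Ctl.Ptn + Sbt → Pdt + Ctl (31.02 M⁻¹ min⁻¹)
    2 Ctl ⇌ Ctl2, settled at all times (255.0 M⁻¹)
    Sbt + Ptn ⇌ Sbt.Ptn, settled at all times (0.3570 M⁻¹)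

Carried to Wednesday's run, the late orders 0.936 and 0.704 put its early rate at 0.498 of Thursday's, and the simulated rates, 0.029 M min⁻¹ over 0.058 M min⁻¹, stand at 0.506. Ptn, drawing Ctl into Ctl.Ptn, also draws it out of Ctl2, so [Ptn] counts for more in Thursday's run: its order is 0.67 with that binding and 0.38 in the simulated run without it.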